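**Plan**

- Working ring numbering: C1 gem-diprenyl carbon, C2 ketone, C3 acyl-bearing carbon, C4 enol carbon, C5 carbinol stereocentre, C6 ketone (systematic names below carry their own locants).
- Retrosynthesis, late cuts: the C5 O–H is masked as a silyl ether, and the C5 prenyl group is traced to an (E)-but-2-enyl group (cross-metathesis). The C5–CH2 bond is then cut by a Claisen transform, which applies because the single six-membered ring carries a tertiary carbinol C5 with an allylic chain next to ketone C6. This leads to an O6 (R)-but-3-en-2-yl, O5-silyl dienol ether.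
- Earlier cuts: both C1–prenyl bonds (alkylative dearomatisation), the O6–butenyl bond (Mitsunobu), the O5–Si bond and the C5–O bond (formylation, Dakin oxidation), back to isobutyrylphloroglucinol.
- Forward order: no ring is formed. The benzene ring of the acylphloroglucinol is oxygenated, silylated at the new oxygen, etherified at the para oxygen and dearomatised by gem-diprenylation. Only then is the last side chain joined at C5 by the rearrangement, followed by metathesis and desilylation.
- Stereochemistry: the only stereocentre, C5 (R), comes from (S)-but-3-en-2-ol. The Mitsunobu step inverts it to the (R)-ether, and the rearrangement relays it to C5 by 1,3-chirality transfer through a chair transition state.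

Key step: step 8

Assumption: in step 2 the formyl group is taken to enter ortho to the free phenol; entry at the other open ring carbon would give an isomer that steps 3 to 5 convert into the same compound 8.

**Route**

Step 1
Reactants: 1 1-(2,4,6-trihydroxyphenyl)-2-methylpropan-1-one
Product: 2 1-[2,4-bis(benzyloxy)-6-hydroxyphenyl]-2-methylpropan-1-one
Conditions: BnBr (2.1 equiv), K2CO3, DMF, 23 °C
Reagents that add atoms: benzyl bromide, BrCc1ccccc1
Why: Williamson etherification of an acylphloroglucinol takes the para hydroxyl and one ortho hydroxyl and should stop there, because the last hydroxyl is held in a hydrogen bond to the ketone, and leaving exactly one chelated phenol is what later lets the new hydroxyl be silylated selectively.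

Step 2
Reactants: 2 1-[2,4-bis(benzyloxy)-6-hydroxyphenyl]-2-methylpropan-1-one
Product: 4 4,6-bis(benzyloxy)-2-hydroxy-3-(2-methylpropanoyl)benzaldehyde, via aryl iminium chloride 3 (not isolated)
Conditions: POCl3, DMF, MeCN, 0 to 23 °C; then aq NaOAc
Reagents that add atoms: N,N-dimethylformamide, CN(C)C=O; water, O
Why: Vilsmeier–Haack formylation is an electrophilic aromatic substitution that the three oxygen donors should direct to the open carbon next to the free phenol, while the α-branched isobutyryl ketone offers no methyl group for the competing chromone-forming attack of the chloroiminium reagent.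

Step 3
Reactants: 4 4,6-bis(benzyloxy)-2-hydroxy-3-(2-methylpropanoyl)benzaldehyde
Product: 6 1-[4,6-bis(benzyloxy)-2,3-dihydroxyphenyl]-2-methylpropan-1-one, via aryl formate 5 (not isolated)
Conditions: H2O2 (30% aq), NaOH, THF/H2O, 0 °C; then 1 M HCl
Reagents that add atoms: hydrogen peroxide, OO
Why: In this Dakin oxidation hydroperoxide adds to the ortho-hydroxy aldehyde, the electron-rich aryl group migrates to oxygen and the formate is hydrolysed in the flask, whereas the hindered, chelated aryl ketone reacts far more slowly and no alkene is yet present.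

Step 4
Reactants: 6 1-[4,6-bis(benzyloxy)-2,3-dihydroxyphenyl]-2-methylpropan-1-one
Product: 7 1-[4,6-bis(benzyloxy)-3-{[tert-butyl(dimethyl)silyl]oxy}-2-hydroxyphenyl]-2-methylpropan-1-one
Conditions: TBSCl (1.1 equiv), imidazole, DMF, 0 to 23 °C
Reagents that add atoms: tert-butyldimethylsilyl chloride, CC(C)(C)[Si](C)(C)Cl
Why: Imidazole-mediated silylation of a phenol should pick the C3 hydroxyl, since the only other hydroxyl is chelated to the ketone, the same bias that governs mono-alkylation of 2,3-dihydroxyaryl ketones.

Step 5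
Reactants: 7 1-[4,6-bis(benzyloxy)-3-{[tert-butyl(dimethyl)silyl]oxy}-2-hydroxyphenyl]-2-methylpropan-1-one
Product: 8 1-(3-{[tert-butyl(dimethyl)silyl]oxy}-2,4,6-trihydroxyphenyl)-2-methylpropan-1-one
Conditions: H2 (1 atm), Pd/C, EtOAc, 23 °C
Reagents that add atoms: none
Why: Catalytic hydrogenolysis cleaves both benzyl ethers under neutral conditions that leave the aryl silyl ether and the chelated aryl ketone alone, and it is placed before any alkene enters the molecule.

Step 6
Reactants: 8 1-(3-{[tert-butyl(dimethyl)silyl]oxy}-2,4,6-trihydroxyphenyl)-2-methylpropan-1-one; 9 (S)-but-3-en-2-ol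
Product: 10 1-{4-[(2R)-but-3-en-2-yloxy]-3-{[tert-butyl(dimethyl)silyl]oxy}-2,6-dihydroxyphenyl}-2-methylpropan-1-one
Conditions: PPh3, DIAD, THF, 0 °C
Reagents that add atoms: (S)-but-3-en-2-ol 9, O[C@@H](C)C=C
Why: In this Mitsunobu etherification the para hydroxyl is the most acidic phenol and the only one not flanking the acyl group, and SN2 displacement of the activated secondary allylic alcohol inverts its centre from S to R.

Step 7
Reactants: 10 1-{4-[(2R)-but-3-en-2-yloxy]-3-{[tert-butyl(dimethyl)silyl]oxy}-2,6-dihydroxyphenyl}-2-methylpropan-1-one; 11 prenyl bromide (1-bromo-3-methylbut-2-ene)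
Product: 13 5-[(2R)-but-3-en-2-yloxy]-4-{[tert-butyl(dimethyl)silyl]oxy}-3-hydroxy-6,6-bis(3-methylbut-2-enyl)-2-(2-methylpropanoyl)cyclohexa-2,4-dien-1-one, via mono-C-prenylated phenol 12 (not isolated)
Conditions: LiN(SiMe3)2 (3.1 equiv), prenyl bromide (2.2 equiv), THF, −20 to 0 °C; then aq NH4Cl
Reagents that add atoms: prenyl bromide 11, CC(C)=CCBr
Why: In this alkylative dearomatisation of an acylphloroglucinol the lithium bis-phenoxide is C-alkylated twice at the one unsubstituted ring carbon, the second alkylation creating quaternary C1 and turning the adjacent phenoxide into the C2 ketone, while the lithium counter-ion in THF disfavours O-alkylation and the silyloxy-bearing carbon is shielded.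

Step 8
Reactants: 13 5-[(2R)-but-3-en-2-yloxy]-4-{[tert-butyl(dimethyl)silyl]oxy}-3-hydroxy-6,6-bis(3-methylbut-2-enyl)-2-(2-methylpropanoyl)cyclohexa-2,4-dien-1-one
Product: 14 (6R)-6-[(2E)-but-2-enyl]-6-{[tert-butyl(dimethyl)silyl]oxy}-5-hydroxy-2,2-bis(3-methylbut-2-enyl)-4-(2-methylpropanoyl)cyclohex-4-ene-1,3-dione
Conditions: PhMe (degassed), 100 °C, sealed tube
Reagents that add atoms: none
Why: This is a concerted [3,3]-sigmatropic (Claisen) rearrangement of an allyl enol ether: the bond from O6 to the butenyl carbinol carbon breaks as the terminal CH2 of the butenyl group bonds to C5, so the C5=C6 enol ether becomes the C6 ketone and C5 becomes the fully substituted silyloxy carbon, and no ring is closed. The closest known reaction type is the Claisen rearrangement of secondary allyl enol ethers with 1,3-chirality transfer to a quaternary carbon, with the silyl enol ethers of α-allyloxy ketones and the 3-O-allyl ascorbates as the nearest relatives, since both form a tertiary carbinol at the accepting carbon. The C5 configuration is controlled by the (R)-carbinol carbon through a chair transition state in which its methyl group and ring carbon C4 are equatorial and the silyloxy group is axial, which places the new C–C bond on the face that gives (R) at C5 and makes the new alkene E. Site selectivity is secured because C1 is quaternary, so C5 is the only enol terminus the O6 allyl group can reach, and the two ring faces are otherwise equivalent because C1 carries two identical prenyl groups. The selectivity that has to hold is chair over boat and equatorial over axial methyl; the gem-diprenyl group at C1 penalises both alternatives, because the boat puts the central allyl carbon over the ring and the axial methyl points at a C1 prenyl group. The chelated C4 enol and the three prenyl groups should be spectators at this temperature.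

Step 9
Reactants: 14 (6R)-6-[(2E)-but-2-enyl]-6-{[tert-butyl(dimethyl)silyl]oxy}-5-hydroxy-2,2-bis(3-methylbut-2-enyl)-4-(2-methylpropanoyl)cyclohex-4-ene-1,3-dione; 15 2-methylbut-2-ene
Product: 16 (6R)-6-{[tert-butyl(dimethyl)silyl]oxy}-5-hydroxy-2,2,6-tris(3-methylbut-2-enyl)-4-(2-methylpropanoyl)cyclohex-4-ene-1,3-dione
Conditions: 2-methylbut-2-ene (excess), RuCl2(H2IMes)(PCy3)(=CHPh) (second-generation Grubbs catalyst, 5 mol %), CH2Cl2, 40 °C
Reagents that add atoms: 2-methylbut-2-ene 15, CC=C(C)C
Why: Olefin cross-metathesis with 2-methylbut-2-ene exchanges the ethylidene terminus of the but-2-enyl group for an isopropylidene, the three existing prenyl groups can only undergo degenerate exchange, and the C5 stereocentre is not touched.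

Step 10
Reactants: 16 (6R)-6-{[tert-butyl(dimethyl)silyl]oxy}-5-hydroxy-2,2,6-tris(3-methylbut-2-enyl)-4-(2-methylpropanoyl)cyclohex-4-ene-1,3-dione
Product: 17 (6R)-5,6-dihydroxy-2,2,6-tris(3-methylbut-2-enyl)-4-(2-methylpropanoyl)cyclohex-4-ene-1,3-dione (target)
Conditions: Et3N·3HF, MeCN, 23 °C
Reagents that add atoms: none
Why: Fluoride-mediated desilylation under mildly acidic, non-basic conditions should free the tertiary alcohol (the neighbouring enol can assist by accepting the silyl group) without base-induced acyloin ring contraction or acid-induced cyclisation onto a prenyl group, so the (R) configuration is kept.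

**Compound list**

1 | 1-(2,4,6-trihydroxyphenyl)-2-methylpropan-1-one | CC(C)C(=O)c1c(O)cc(O)cc1O | starting material
2 | 1-[2,4-bis(benzyloxy)-6-hydroxyphenyl]-2-methylpropan-1-one | CC(C)C(=O)c1c(O)cc(OCc2ccccc2)cc1OCc1ccccc1 | intermediate
3 | N-{[4,6-bis(benzyloxy)-2-hydroxy-3-(2-methylpropanoyl)phenyl]methylidene}-N-methylmethanaminium chloride (not isolated) | CC(C)C(=O)c1c(O)c(C=[N+](C)C)c(OCc2ccccc2)cc1OCc1ccccc1.[Cl-] | intermediate
4 | 4,6-bis(benzyloxy)-2-hydroxy-3-(2-methylpropanoyl)benzaldehyde | CC(C)C(=O)c1c(O)c(C=O)c(OCc2ccccc2)cc1OCc1ccccc1 | intermediate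
5 | 4,6-bis(benzyloxy)-2-hydroxy-3-(2-methylpropanoyl)phenyl formate (not isolated) | CC(C)C(=O)c1c(O)c(OC=O)c(OCc2ccccc2)cc1OCc1ccccc1 | intermediate
6 | 1-[4,6-bis(benzyloxy)-2,3-dihydroxyphenyl]-2-methylpropan-1-one | CC(C)C(=O)c1c(O)c(O)c(OCc2ccccc2)cc1OCc1ccccc1 | intermediate
7 | 1-[4,6-bis(benzyloxy)-3-{[tert-butyl(dimethyl)silyl]oxy}-2-hydroxyphenyl]-2-methylpropan-1-one | CC(C)C(=O)c1c(O)c(O[Si](C)(C)C(C)(C)C)c(OCc2ccccc2)cc1OCc1ccccc1 | intermediate
8 | 1-(3-{[tert-butyl(dimethyl)silyl]oxy}-2,4,6-trihydroxyphenyl)-2-methylpropan-1-one | CC(C)C(=O)c1c(O)c(O[Si](C)(C)C(C)(C)C)c(O)cc1O | intermediate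
9 | (S)-but-3-en-2-ol | O[C@@H](C)C=C | starting material
10 | 1-{4-[(2R)-but-3-en-2-yloxy]-3-{[tert-butyl(dimethyl)silyl]oxy}-2,6-dihydroxyphenyl}-2-methylpropan-1-one | CC(C)C(=O)c1c(O)c(O[Si](C)(C)C(C)(C)C)c(O[C@H](C)C=C)cc1O | intermediate
11 | prenyl bromide (1-bromo-3-methylbut-2-ene) | CC(C)=CCBr | starting material
12 | 1-{4-[(2R)-but-3-en-2-yloxy]-3-{[tert-butyl(dimethyl)silyl]oxy}-2,6-dihydroxy-5-(3-methylbut-2-enyl)phenyl}-2-methylpropan-1-one (not isolated) | CC(C)C(=O)c1c(O)c(O[Si](C)(C)C(C)(C)C)c(O[C@H](C)C=C)c(CC=C(C)C)c1O | intermediate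
13 | 5-[(2R)-but-3-en-2-yloxy]-4-{[tert-butyl(dimethyl)silyl]oxy}-3-hydroxy-6,6-bis(3-methylbut-2-enyl)-2-(2-methylpropanoyl)cyclohexa-2,4-dien-1-one | CC(C)=CCC1(CC=C(C)C)C(=O)C(C(=O)C(C)C)=C(O)C(O[Si](C)(C)C(C)(C)C)=C1O[C@H](C)C=C | intermediate
14 | (6R)-6-[(2E)-but-2-enyl]-6-{[tert-butyl(dimethyl)silyl]oxy}-5-hydroxy-2,2-bis(3-methylbut-2-enyl)-4-(2-methylpropanoyl)cyclohex-4-ene-1,3-dione | CC(C)=CCC1(CC=C(C)C)C(=O)C(C(=O)C(C)C)=C(O)[C@](O[Si](C)(C)C(C)(C)C)(C/C=C/C)C1=O | intermediate
15 | 2-methylbut-2-ene | CC=C(C)C | starting material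
16 | (6R)-6-{[tert-butyl(dimethyl)silyl]oxy}-5-hydroxy-2,2,6-tris(3-methylbut-2-enyl)-4-(2-methylpropanoyl)cyclohex-4-ene-1,3-dione | CC(C)=CCC1(CC=C(C)C)C(=O)C(C(=O)C(C)C)=C(O)[C@](O[Si](C)(C)C(C)(C)C)(CC=C(C)C)C1=O | intermediate
17 | (6R)-5,6-dihydroxy-2,2,6-tris(3-methylbut-2-enyl)-4-(2-methylpropanoyl)cyclohex-4-ene-1,3-dione | CC(C)=CCC1(CC=C(C)C)C(=O)C(C(=O)C(C)C)=C(O)[C@](O)(CC=C(C)C)C1=O | target

**Step count and risks**

Total step count: 10. Longest linear sequence: 10 steps (from 1).

Steps most likely to fail:

1. Step 7 (gem-diprenylation with dearomatisation). O-prenylation of the chelated phenoxides may compete with the second C-alkylation, alkylation may occur at the silyloxy-bearing carbon, and the base may move the silyl group between neighbouring oxygens. The fallback dearomatises before etherifying; it sets out from 8 and returns at 13. The tri-lithium phenoxide of 8 (LiN(SiMe3)2, THF, 0 °C) is alkylated with 11. As in the classical lupulone-type alkylation of a free acylphloroglucinol with a single open ring carbon, this should pass through 1-[3-{[tert-butyl(dimethyl)silyl]oxy}-2,4,6-trihydroxy-5-(3-methylbut-2-enyl)phenyl]-2-methylpropan-1-one F1. It should then give 4-{[tert-butyl(dimethyl)silyl]oxy}-3,5-dihydroxy-6,6-bis(3-methylbut-2-enyl)-2-(2-methylpropanoyl)cyclohexa-2,4-dien-1-one F2. Mitsunobu etherification of F2 with 9 (PPh3, DIAD, THF) should take place at the enol oxygen remote from the acyl group, the position known to be taken when such dearomatised acylphloroglucinols are O-alkylated, and this gives 13.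

2. Step 8 (Claisen rearrangement). Leakage through a boat transition state, or ionisation and recombination of the secondary allylic ether, would lower the enantiomeric purity at C5. Thermal loss of butadiene or silyl migration from O5 to O4 would consume the substrate. The fallback rearranges the unprotected enol; it sets out from 13 and returns at 17. Desilylation of 13 (Et3N·3HF, MeCN) should give 5-[(2R)-but-3-en-2-yloxy]-3,4-dihydroxy-6,6-bis(3-methylbut-2-enyl)-2-(2-methylpropanoyl)cyclohexa-2,4-dien-1-one F3. Heating F3 (PhMe, 80 °C, argon) should give (6R)-6-[(2E)-but-2-enyl]-5,6-dihydroxy-2,2-bis(3-methylbut-2-enyl)-4-(2-methylpropanoyl)cyclohex-4-ene-1,3-dione F4; the precedent is the Claisen rearrangement of 3-O-allyl ascorbates, where a free hydroxyl sits on the accepting carbon. The axial group in the chair is then a small hydroxyl instead of a silyloxy group. Cross-metathesis of F4 with 15 under the conditions of step 9 gives 17 directly, so step 10 falls away.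

3. Step 6 (Mitsunobu etherification). SN2′ attack would give the achiral linear but-2-enyl ether, partial loss of configuration would erode the stereochemical purity carried into step 8, and an ortho phenol may be etherified. The fallback sets the ether stereocentre by catalyst control; it sets out from 8 and returns at 10. The mono-lithium phenoxide of 8 undergoes iridium-catalysed branched-selective asymmetric allylic etherification with (E)-but-2-enyl methyl carbonate ([Ir(cod)Cl]2, the enantiomer of the chiral phosphoramidite ligand that delivers the (R)-ether, THF). This gives 10 in one operation and makes no new compound.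

Further compounds
F1 | step 7 | 1-[3-{[tert-butyl(dimethyl)silyl]oxy}-2,4,6-trihydroxy-5-(3-methylbut-2-enyl)phenyl]-2-methylpropan-1-one | CC(C)C(=O)c1c(O)c(O[Si](C)(C)C(C)(C)C)c(O)c(CC=C(C)C)c1O
F2 | step 7 | 4-{[tert-butyl(dimethyl)silyl]oxy}-3,5-dihydroxy-6,6-bis(3-methylbut-2-enyl)-2-(2-methylpropanoyl)cyclohexa-2,4-dien-1-one | CC(C)=CCC1(CC=C(C)C)C(=O)C(C(=O)C(C)C)=C(O)C(O[Si](C)(C)C(C)(C)C)=C1O
F3 | step 8 | 5-[(2R)-but-3-en-2-yloxy]-3,4-dihydroxy-6,6-bis(3-methylbut-2-enyl)-2-(2-methylpropanoyl)cyclohexa-2,4-dien-1-one | CC(C)=CCC1(CC=C(C)C)C(=O)C(C(=O)C(C)C)=C(O)C(O)=C1O[C@H](C)C=C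
F4 | step 8 | (6R)-6-[(2E)-but-2-enyl]-5,6-dihydroxy-2,2-bis(3-methylbut-2-enyl)-4-(2-methylpropanoyl)cyclohex-4-ene-1,3-dione | CC(C)=CCC1(CC=C(C)C)C(=O)C(C(=O)C(C)C)=C(O)[C@](O)(C/C=C/C)C1=O
F0 | step 6 | none | none
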